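A computed percentage can be exact and still answer another question, because one adduct may hold two complexes while the count gives it the weight of one.

    starting complex + incoming ligand ⇌ leaving ligand + complex with one exchanged (K1 = 0.22, k1 = 56 M⁻¹ s⁻¹, Ea1 = 42.0 kJ mol⁻¹, ΔH1 = −39.0 kJ mol⁻¹)
    complex with one exchanged + incoming ligand ⇌ leaving ligand + complex with two exchanged (K2 = 0.73, k2 = 160 M⁻¹ s⁻¹, Ea2 = 41.0 kJ mol⁻¹, ΔH2 = 36.0 kJ mol⁻¹)
    starting complex + complex with two exchanged ⇌ idle adduct A, settled at all times (K3 = 16000 M⁻¹, ΔH3 = 17.0 kJ mol⁻¹)
    leaving ligand + incoming ligand ⇌ idle adduct B, settled at all times (K4 = 550 M⁻¹, ΔH4 = −8.00 kJ mol⁻¹)
    scavenger + leaving ligand → scavenged by-product (k5 = 10000 M⁻¹ s⁻¹, Ea5 = 28.0 kJ mol⁻¹)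
    (constants at 5 °C)

| flask | starting complex | incoming ligand | scavenger | temperature | time |
|---|---|---|---|---|---|
| summer | 0.0010 M | 2.00 equiv | 0.300 equiv | 5 °C | 5.0 s |
| dusk | 0.0010 M | 2.00 equiv | 0.300 equiv | 25 °C | 5.0 s |
| noon | 0.0010 M | 2.00 equiv | 0.300 equiv | 45 °C | 5.0 s |

- percent here means starting complex units held: one idle adduct A counts as two
- what is said of complex with two exchanged includes idle adduct A
- what is said of leaving ligand includes idle adduct B
- all constants are for 5 °C and move with temperature by the activation energies and enthalpies
- in an amount of complex with two exchanged, one idle adduct A counts as one complex with two exchanged

- which of these there is most of at the end, counted by the starting complex in it, summer (complex with one exchanged / complex with two exchanged / starting complex)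
- which of these there is most of at the end, counted by the starting complex in it, dusk (complex with one exchanged / complex with two exchanged / starting complex)
- which of these there is most of at the end, counted by the starting complex in it, noon (complex with one exchanged / complex with two exchanged / starting complex)
- the largest of these amounts at the end, in percent of the starting complex charged, summer
- the largest of these amounts at the end, in percent of the starting complex charged, dusk
- the largest of these amounts at the end, in percent of the starting complex charged, noon

Idle adduct A holds one starting complex and one complex with two exchanged, so the dusk flask is read by comparing two amounts: the free starting complex and the concentration at which the adduct lets go. Step 3 at dusk has the constant 26200 M⁻¹. Its inverse, 3.82 × 10⁻⁵ M, is the concentration of starting complex at which free and bound complex with two exchanged stand equal: the release concentration, the usual dissociation constant. Step 3 is kept at balance, so at every moment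

free share = 1 / (1 + starting complex / release concentration).

The charge of starting complex, 0.0010 M, lies far above the release concentration, so the free form is the small correction, a share of 3.68% at that level. A complex with two exchanged takes one unit of the charge when free and two when bound, so each one counted takes two units minus the free share:

count = (charge − starting complex − complex with one exchanged) / (2 − free share).

As a trial for dusk, starting complex is set at a quarter of its charge and complex with one exchanged is neglected. The free share is then 13.2% and the count 40.2%. The reckoning goes no further, since that level of starting complex is a chosen value and not an outcome.

The forecast names starting complex for summer at 47%, complex with two exchanged for dusk at 67%, and complex with two exchanged for noon at 78%. Its ground is that “adduct A, counted as two units, pulls the material into the two-exchanged pool”. Its dusk figure stands higher than the trial count above.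

The simulation gives starting complex in summer at 51.2%, complex with two exchanged at dusk at 36.4%, and complex with two exchanged at noon at 41.3%.

At the end of the dusk flask, free starting complex, 2.69 × 10⁻⁴ M, still stands above the release concentration, which makes the free share 12.4%. Each counted complex with two exchanged therefore takes two units minus that share, and the dusk count of 36.4% takes 68.3% of the charge, against the forecast's 67%.

In the neighbouring flask with 5.00 equiv of incoming ligand, at the dusk temperature, starting complex ends at 5.62% and complex with one exchanged at 2.14%. The same reckoning gives a free share of 40.5% and a count of 57.8%. The computed amount there is 57.8%.

The rate constants were chosen freely.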